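Repeating the midnight flask, budget it by its protic impurity rather than by its reagent.

| flask | starting material | reagent in the second phase | protic impurity | remark | time | volume of the second phase over the first |
|---|---|---|---|---|---|---|
| midnight | 20 mM | 20 mM | 10 mM | the very flask that is asked about, followed so far |  |  |
| dawn | 20 mM | 40 mM | 10 mM | run made earlier |  |  |
| flask | 20 mM | 20.0 mM | 10.0 mM |  | 6.0 d | 1.0 |

- midnight (time / d: target / %, starting material / %): 0.500: 0.4, 30.5; 1.04: 4.3, 22.7; 1.67: 9.0, 20.0; 2.08: 11.5, 18.6; 2.50: 13.1, 15.8; 3.00: 15.1, 15.1
- dawn (time / d: target / %, starting material / %): 0.417: 2.2, 29.0; 0.833: 6.6, 26.0; 1.25: 11.2, 20.3; 1.67: 15.0, 17.5; 2.08: 22.2, 13.9; 2.50: 22.9, 12.7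

(standard deviation of a reading: 1 percentage point)

- what is said of target includes product in the second phase
- in the second phase: reagent in the second phase, product in the second phase; everything else is in the first
- charges count per volume of the first phase; a concentration in a rate is the amount of a species over the volume of its own phase; every rate counts per litre of the first phase
- the analysis behind the earlier runs scatters by 1 percentage point, standard deviation
- the earlier runs hold the two phases in the same ratio of volumes as the flask asked about
- what has gone from starting material into another species counts as reacted, even if it can come back

- how much target and product in the second phase together there is at 6.0 d, in percent of the starting material charged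
- part of the starting material charged that has reacted at 6.0 d

By the first reading the midnight run had lost 69.1% of its starting material as neither starting material nor target. The dawn run, with twice the reagent, had lost 68.8%. The two losses differ by 0.3 percentage points against a scatter of 1 point.

My assumption: the impurity removes starting material one for one. It is then the limiting reagent of that sink, and the sink ceiling, impurity charge over starting-material charge, is 50.0%. That leaves a pool of 50.0%. The early loss exceeds the ceiling, so on that assumption part of it sits elsewhere, and I take that for a reservoir that can return.

From 1.04 d to 3.00 d, the midnight readings of [starting material] decay at 0.208 d⁻¹, which, carried on, gives 8.09% at 6.0 d. Taking the sink as full and the pool less target as proportional to starting material, I reckon 31.3% target and 91.9% reacted.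

The forecast says 24% target and 91% reacted, “allowing some reservoir return”, lower than mine on target.

The flask gives 27.5% target and 92.2% reacted.

    reagent in the reaction phase ⇌ reagent in the second phase, rate k1*([reagent in the reaction phase] - [reagent in the second phase]/K1) per volume of the first phase (partition coefficient = 1.90, kL = 0.00920 h⁻¹)
    starting material + reagent in the reaction phase → target (k = 9.40 M⁻¹ h⁻¹)
    target ⇌ product in the second phase, rate k3*([target] - [product in the second phase]/K3) per volume of the first phase (partition coefficient = 0.700, kL = 0.0620 h⁻¹)
    target → decomposed product (k = 0.00280 h⁻¹)
    starting material ⇌ dormant form (K = 1.50, k = 0.730 h⁻¹)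
    starting material + protic impurity → quenched substrate (k = 8.10 M⁻¹ h⁻¹)

In the flask, quenched substrate reaches 49.0% at 6.00 d, beside the ceiling. With 2.5 mM of impurity, the neighbour's ceiling is 12.5% and its pool 87.5%.

| at 6.0 d | ceiling | quenched substrate | target |
|---|---|---|---|
| midnight | 50.0% | 49.0% | 27.5% |
| neighbour | 12.5% | 12.5% | 34.4% |

From the midnight flask to the neighbour the pool grows by 38 points and target by 6.9 points, while the neighbour holds 19.3% starting material and 29.2% dormant form.

All runs were generated by integration for an exercise, noise included.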